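The earlier runs and the new flask stem from a simulated flask from invented constants; scatter was added.

**The vessel.** The vessel is closed, stirred and held at one temperature, and the same charge of second substrate, partner, free catalyst and added ligand went into every flask.

| flask | starting material | second substrate | partner | free catalyst | added ligand | temperature | remark | time |
|---|---|---|---|---|---|---|---|---|
| south | 0.080 M | 0.12 M | 0.24 M | 0.12 mM | 62 µM | 35 °C | run made earlier |  |
| north | 0.18 M | 0.12 M | 0.24 M | 0.12 mM | 62 µM | 52 °C | run made earlier |  |
| Monday's | 0.12 M | 0.120 M | 0.240 M | 0.12 mM | 62 µM | 65 °C |  | 5.0 min |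
| Friday's | 0.12 M | 0.120 M | 0.240 M | 0.12 mM | 62 µM | 40 °C |  | 5.0 min |

| run | time / min | target / % |
|---|---|---|
| south | 1.33 | 5.3 |
| south | 4.00 | 15.9 |
| south | 8.00 | 25.9 |
| south | 12.0 | 32.3 |
| south | 20.0 | 40.9 |
| north | 0.833 | 3.9 |
| north | 1.33 | 6.1 |
| north | 2.00 | 6.7 |
| north | 4.00 | 11.0 |
| north | 6.00 | 12.5 |
| north | 10.0 | 14.2 |

(readings scatter by 1 percentage point)

* the flask that comes out highest in amount of target, in percent of the starting material charged, or "all alike" when all lie within 1.5 percentage points (Monday's / Friday's / all alike)
* target at the end, in percent of the starting material charged, Monday's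
* target at the end, in percent of the starting material charged, Friday's

- the numbers in the tables scatter with a standard deviation of 1 percentage point

**An odd pair.** North ran at 52 °C and south at 35 °C, yet north showed 14.2% at 10.0 min while colder south had 25.9% at 8.00 min. Up to 1.33 min the mean rate of target, as a share of the charge, read 0.0398 min⁻¹ in south and 0.0459 min⁻¹ in north, but the two readings behind these rates differ by 0.8 points with a scatter of 1 point, so I could not tell the two opening rates apart.

**Working time.** So I looked instead at how long that rate lasted. I divided each last reading by its opening rate and got 10.3 min for south and 3.10 min for north. This quotient, the minutes of opening rate that the last reading is worth, I called the working time.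

**My reckoning.** I carried the logarithm of the working time in a straight line through temperature, which gave 7.21 min for Friday's and 1.24 min for Monday's. I took the mean opening rate 0.0429 min⁻¹ and let it fade exponentially with the working time as time constant. That gave 5.21% for Monday's and 15.5% for Friday's. The same curve, with the mean opening rate and south's working time, gives south 14.2% at 4.00 min, against the reading 15.9%, so it runs 1.7 points low there. Added to Friday's, that error made 17.2%.

**The forecast.** It named Friday's, with 9% for Monday's and 17% for Friday's, on the view that “Heat then hurts”. My Monday's figure was lower than its 9%.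

**The result.**

    starting material + free catalyst ⇌ catalyst intermediate A (K = 8.20 M⁻¹, k = 4800 M⁻¹ min⁻¹, Ea = 41.0 kJ mol⁻¹, ΔH = −90.0 kJ mol⁻¹)
    partner + catalyst intermediate A → free catalyst + target (k = 2100 M⁻¹ min⁻¹, Ea = 37.0 kJ mol⁻¹)
    second substrate + free catalyst ⇌ catalyst intermediate B (K = 240 M⁻¹, k = 9500 M⁻¹ min⁻¹, Ea = 38.0 kJ mol⁻¹, ΔH = −10.0 kJ mol⁻¹)
    partner + catalyst intermediate B → free catalyst + second product (k = 6100 M⁻¹ min⁻¹, Ea = 50.0 kJ mol⁻¹)
    2 free catalyst ⇌ resting dimer, settled at all times (K = 36000 M⁻¹, ΔH = −44.0 kJ mol⁻¹)
    free catalyst + added ligand ⇌ idle complex, settled at all times (K = 7100 M⁻¹, ΔH = −22.0 kJ mol⁻¹)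
    partner + target → over-reaction product (k = 0.430 M⁻¹ min⁻¹, Ea = 68.0 kJ mol⁻¹)
    (constants at 40 °C)

Friday's came out highest, 18.3% against 4.97% for Monday's. Monday's result divided by the mean opening rate reads 1.16 min, beside the reckoned 1.24 min. The neighbouring flask is Monday's with c(partner) at 0.060 M. Supposing the opening rate proportional to partner, the same reckoning gives 1.30%, but it made 0.289%, a working time of 0.270 min. In that neighbour, partner, the limiting reagent, stood at 0% at the end, with second product at 0.0596 M.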